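**Plan**

1. The target is a symmetrical urea of an achiral benzylamine. The ring is numbered C1 (CH2N), C2 (Br), C3 (OH), C4 (OH), C5 (Br), C6 (Br). The retrosynthesis cuts the two urea N–C(=O) bonds first, then the C5–Br and C6–Br bonds, and last the ring bonds C2–C3 and C6–C1.
2. The enabling feature is the C2 bromine wedged between the carbon-bearing C1 and the oxygen-bearing C3, with a second oxygen on C4. C1–C2 map onto a 3-bromopropiolate, whose ester carbon becomes the CH2N carbon. C3–C6 map onto 3-methoxyfuran, whose ring oxygen ends as the C3 hydroxyl and whose methoxy group is the C4 oxygen.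
3. Forward: methyl propiolate is brominated, and the only carbocycle arises in one pot by furan–alkyne cycloaddition and acid opening of the oxygen bridge. Ether cleavage, bromination at C5 and C6, and re-methylation follow.
4. The ester is taken to the benzylamine through the alcohol and the azide, two amine molecules are joined with carbonyldiimidazole, and boron tribromide frees the four phenols.
5. Stereochemistry: the target has no stereocentre; the two bridgehead centres of the racemic cycloadduct disappear on aromatisation.

Key step: step 2

Remark: positions on all aromatic intermediates are discussed with the target ring numbering given in line 1.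

**Step 1**
Reactants: 1 methyl propiolate
Product: 2 methyl 3-bromopropiolate
Conditions: N-bromosuccinimide (1.1 equiv), AgNO3 (0.1 equiv), acetone, rt
Reagents that add atoms: N-bromosuccinimide, O=C1CCC(=O)N1Br
Why: Silver-catalysed electrophilic bromination of a terminal alkyne (a silver acetylide intercepted by N-bromosuccinimide) is the standard entry to 3-bromopropiolates and leaves the ester untouched.

**Step 2**
Reactants: 2 methyl 3-bromopropiolate; 3 3-methoxyfuran
Product: 5 methyl 2-bromo-3-hydroxy-4-methoxybenzoate, via oxanorbornadiene 4 (not isolated)
Conditions: 3 added slowly to 2 (1.1 equiv), CH2Cl2, 0 °C to rt, dark; then CF3CO2H (0.1 equiv), 0 °C to rt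
Reagents that add atoms: none
Why: The methoxy-activated furan should add across the electron-poor bromoynoate in a strongly asynchronous normal-demand Diels–Alder reaction to give racemic 4; CF3CO2H then protonates the bridge oxygen, the C–O bond at bridgehead C1 of 4 (next to the ester-bearing carbon, target C6) ionises to a cation stabilised through the C6=C5 enol ether by the methoxy group, and loss of the proton from the carbinol carbon gives the phenol. The closest known reaction type is the furan–alkynoate [4+2] cycloaddition (as with furan or 2-methylfuran and 3-bromopropiolates) followed by acid isomerisation of an alkoxy-oxanorbornadiene to a phenol. The benzene ring closes by intermolecular [4+2] annulation that forms the C2–C3 and C6–C1 bonds together, four ring atoms coming from the furan and two from the alkyne, and the oxygen bridge is a temporary second ring opened in the same pot. No stereocentre survives, because both bridgehead centres of 4 become aromatic carbons. The regiochemistry needed (furan C2, next to the methoxy group, bonding to the bromine-bearing alkyne carbon) rests on the largest HOMO coefficient at furan C2 matching the largest LUMO coefficient at the beta carbon of the ynoate, and the direction of bridge opening is fixed because only ionisation at the bridgehead remote from the methoxy group gives a methoxy-stabilised cation, which leaves the oxygen on C3. Adding the furan slowly to a slight excess of the alkyne limits a second cycloaddition onto 4, and adding anhydrous acid only after the furan is consumed avoids furan polymerisation and enol-ether hydrolysis.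

**Step 3**
Reactants: 5 methyl 2-bromo-3-hydroxy-4-methoxybenzoate
Product: 6 methyl 2-bromo-3,4-dihydroxybenzoate
Conditions: BBr3 (3 equiv), CH2Cl2, −78 °C to 0 °C; then H2O
Reagents that add atoms: none
Why: Boron tribromide ether cleavage (boron binds the oxygens and bromide removes the O-methyl group by SN2) is fast for a methyl ether next to a phenol, and at or below 0 °C the methyl ester and the aryl bromide should not be attacked.

**Step 4**
Reactants: 6 methyl 2-bromo-3,4-dihydroxybenzoate
Product: 7 methyl 2,3,6-tribromo-4,5-dihydroxybenzoate
Conditions: Br2 (2.2 equiv), AcOH, rt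
Reagents that add atoms: bromine, BrBr
Why: In this electrophilic aromatic bromination the only two open positions are ortho (C5) and para (C6) to the catechol hydroxyls, so two equivalents of bromine can give only the required pattern, and the ester- and bromine-deactivated catechol should resist oxidation to the quinone.

**Step 5**
Reactants: 7 methyl 2,3,6-tribromo-4,5-dihydroxybenzoate
Product: 8 methyl 2,3,6-tribromo-4,5-dimethoxybenzoate
Conditions: MeI (4 equiv), K2CO3 (4 equiv), DMF, rt to 40 °C
Reagents that add atoms: iodomethane, CI
Why: Williamson etherification of the two acidic bromine-flanked phenols masks the catechol against the hydride, the phosphoryl azide and the carbonyl donor of the later steps.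

**Step 6**
Reactants: 8 methyl 2,3,6-tribromo-4,5-dimethoxybenzoate
Product: 9 (2,3,6-tribromo-4,5-dimethoxyphenyl)methanol
Conditions: i-Bu2AlH (3 equiv), CH2Cl2, −78 °C to rt; aq. potassium sodium tartrate
Reagents that add atoms: none
Why: Diisobutylaluminium hydride reduction of an ester to the primary alcohol should proceed despite the two ortho bromines because the hydride donor is small, and aryl bromides and methyl ethers are inert to it.

**Step 7**
Reactants: 9 (2,3,6-tribromo-4,5-dimethoxyphenyl)methanol
Product: 11 2,3,6-tribromo-4,5-dimethoxybenzyl azide, via benzyl phosphate 10 (not isolated)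
Conditions: (PhO)2P(O)N3 (1.3 equiv), DBU (1.5 equiv), DMF, 0 °C to 60 °C
Reagents that add atoms: diphenylphosphoryl azide, [N-]=[N+]=NP(=O)(Oc1ccccc1)Oc1ccccc1
Why: In this Thompson-type azidation the amidine base promotes phosphorylation of the alcohol, and the azide ion set free displaces the phosphate by SN2 at the primary benzylic carbon.

**Step 8**
Reactants: 11 2,3,6-tribromo-4,5-dimethoxybenzyl azide
Product: 13 (2,3,6-tribromo-4,5-dimethoxyphenyl)methanamine, via iminophosphorane 12 (not isolated)
Conditions: PPh3 (1.5 equiv), THF, rt; then H2O, 50 °C
Reagents that add atoms: none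
Why: The Staudinger reduction (phosphazide, loss of N2, hydrolysis of the iminophosphorane) reduces the azide without touching the three aryl bromides, which catalytic hydrogenation would endanger.

**Step 9**
Reactants: 13 (2,3,6-tribromo-4,5-dimethoxyphenyl)methanamine (two equivalents)
Product: 15 1,3-bis[(2,3,6-tribromo-4,5-dimethoxyphenyl)methyl]urea, via carbamoylimidazole 14 (not isolated)
Conditions: 1,1'-carbonyldiimidazole (0.5 equiv), THF, rt to 60 °C
Reagents that add atoms: 1,1'-carbonyldiimidazole, O=C(n1ccnc1)n1ccnc1
Why: In this carbonyldiimidazole carbonylation the first primary amine gives the carbamoylimidazole and the second displaces imidazole, so half an equivalent of reagent should give the symmetrical urea.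

**Step 10**
Reactants: 15 1,3-bis[(2,3,6-tribromo-4,5-dimethoxyphenyl)methyl]urea
Product: 16 1,3-bis[(2,3,6-tribromo-4,5-dihydroxyphenyl)methyl]urea
Conditions: BBr3 (10 equiv), CH2Cl2, −78 °C to rt; then H2O
Reagents that add atoms: none
Why: Boron tribromide cleavage of the four aryl methyl ethers is the usual last step for bromophenols; the urea only ties up Lewis acid (hence the excess), and the benzylic C–N bonds should hold because the tribrominated ring disfavours a benzylic cation.

**Compound list**

1 | methyl propiolate | C#CC(=O)OC | starting material
2 | methyl 3-bromopropiolate | COC(=O)C#CBr | intermediate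
3 | 3-methoxyfuran | COc1ccoc1 | starting material
4 | methyl 3-bromo-5-methoxy-7-oxabicyclo[2.2.1]hepta-2,5-diene-2-carboxylate (racemic, not isolated) | COC(=O)C1=C(Br)C2OC1C=C2OC | intermediate
5 | methyl 2-bromo-3-hydroxy-4-methoxybenzoate | COC(=O)c1ccc(OC)c(O)c1Br | intermediate
6 | methyl 2-bromo-3,4-dihydroxybenzoate | COC(=O)c1ccc(O)c(O)c1Br | intermediate
7 | methyl 2,3,6-tribromo-4,5-dihydroxybenzoate | COC(=O)c1c(Br)c(O)c(O)c(Br)c1Br | intermediate
8 | methyl 2,3,6-tribromo-4,5-dimethoxybenzoate | COC(=O)c1c(Br)c(OC)c(OC)c(Br)c1Br | intermediate
9 | (2,3,6-tribromo-4,5-dimethoxyphenyl)methanol | OCc1c(Br)c(OC)c(OC)c(Br)c1Br | intermediate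
10 | (2,3,6-tribromo-4,5-dimethoxyphenyl)methyl diphenyl phosphate (not isolated) | O=P(OCc1c(Br)c(OC)c(OC)c(Br)c1Br)(Oc1ccccc1)Oc1ccccc1 | intermediate
11 | 2,3,6-tribromo-4,5-dimethoxybenzyl azide | [N-]=[N+]=NCc1c(Br)c(OC)c(OC)c(Br)c1Br | intermediate
12 | N-(2,3,6-tribromo-4,5-dimethoxybenzyl)iminotriphenylphosphorane (not isolated) | c1ccc(cc1)P(=NCc1c(Br)c(OC)c(OC)c(Br)c1Br)(c1ccccc1)c1ccccc1 | intermediate
13 | (2,3,6-tribromo-4,5-dimethoxyphenyl)methanamine | NCc1c(Br)c(OC)c(OC)c(Br)c1Br | intermediate
14 | N-(2,3,6-tribromo-4,5-dimethoxybenzyl)-1H-imidazole-1-carboxamide (not isolated) | O=C(NCc1c(Br)c(OC)c(OC)c(Br)c1Br)n1ccnc1 | intermediate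
15 | 1,3-bis[(2,3,6-tribromo-4,5-dimethoxyphenyl)methyl]urea | O=C(NCc1c(Br)c(OC)c(OC)c(Br)c1Br)NCc1c(Br)c(OC)c(OC)c(Br)c1Br | intermediate
16 | 1,3-bis[(2,3,6-tribromo-4,5-dihydroxyphenyl)methyl]urea | O=C(NCc1c(Br)c(O)c(O)c(Br)c1Br)NCc1c(Br)c(O)c(O)c(Br)c1Br | target

**Step count**

Total steps: 10. Longest linear sequence: 10 steps (1 to 16); the route is linear, and step 9 joins two molecules of the same amine.

**Steps most likely to fail**

Step 2. The pairing of this furan with a haloalkynoate is an extension of the known cases. The electron-rich furan may attack the bromoalkyne by conjugate addition and then lose bromide or transfer a proton, giving open-chain alkynylation or alkenylation without ring closure. It may also add with the opposite orientation or polymerise before it cycloadds. The fallback sets out from 3 and 1 and keeps the ring construction but removes bromine from the dienophile. 3-Methoxyfuran and methyl propiolate (toluene, rt to 60 °C; then catalytic CF3CO2H) should give, through methyl 5-methoxy-7-oxabicyclo[2.2.1]hepta-2,5-diene-2-carboxylate F1 (not isolated), methyl 3-hydroxy-4-methoxybenzoate F2. BBr3 in CH2Cl2 should then give methyl 3,4-dihydroxybenzoate F3. Exhaustive bromination with Br2 (3.3 equiv) in AcOH should fill C2, C5 and C6 in one operation, where regiochemistry cannot go wrong, and the route is rejoined at 7.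

Step 7. Displacement at a benzylic carbon flanked by two ortho bromines may be slow, so the phosphate ester could persist or be hydrolysed back to the alcohol on work-up. The fallback sets out from 9 and makes the C–N bond by carbonyl addition instead of substitution. Oxidation with Dess–Martin periodinane in CH2Cl2 should give 2,3,6-tribromo-4,5-dimethoxybenzaldehyde F4. Condensation with NH3 in EtOH in the presence of Ti(OiPr)4 should give (2,3,6-tribromo-4,5-dimethoxyphenyl)methanimine F5 (not isolated), which NaBH4 in the same flask should reduce. The hindered aldehyde disfavours over-alkylation, and the route is rejoined at 13, replacing steps 7 and 8.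

Step 10. Cleavage of four hindered methyl ethers may stall on a poorly soluble urea–boron complex, and long exposure to the Lewis acid could break a benzylic C–N bond. The fallback sets out from 13 and deprotects before the coupling. BBr3 in CH2Cl2, then MeOH, should give 2,3,6-tribromo-4,5-dihydroxybenzylamine F6, handled as its hydrobromide. Treatment with 1,1'-carbonyldiimidazole (0.5 equiv) and i-Pr2NEt in DMF should acylate nitrogen, through N-(2,3,6-tribromo-4,5-dihydroxybenzyl)-1H-imidazole-1-carboxamide F7 (not isolated), and give 16 directly. Any aryl carbonate formed on the acidic bromocatechol is an active ester that the amine or an aqueous NaHCO3 work-up should cleave. This replaces steps 9 and 10, and no Lewis acid meets the urea.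

**Further compounds**

F1 | step 2 | methyl 5-methoxy-7-oxabicyclo[2.2.1]hepta-2,5-diene-2-carboxylate | COC(=O)C1=CC2OC1C=C2OC
F2 | step 2 | methyl 3-hydroxy-4-methoxybenzoate | COC(=O)c1ccc(OC)c(O)c1
F3 | step 2 | methyl 3,4-dihydroxybenzoate | COC(=O)c1ccc(O)c(O)c1
F4 | step 7 | 2,3,6-tribromo-4,5-dimethoxybenzaldehyde | O=Cc1c(Br)c(OC)c(OC)c(Br)c1Br
F5 | step 7 | (2,3,6-tribromo-4,5-dimethoxyphenyl)methanimine | N=Cc1c(Br)c(OC)c(OC)c(Br)c1Br
F6 | step 10 | 2,3,6-tribromo-4,5-dihydroxybenzylamine | NCc1c(Br)c(O)c(O)c(Br)c1Br
F7 | step 10 | N-(2,3,6-tribromo-4,5-dihydroxybenzyl)-1H-imidazole-1-carboxamide | O=C(NCc1c(Br)c(O)c(O)c(Br)c1Br)n1ccnc1
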